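Time comes first: dusk, dawn and winter each stand for 30 d with E held at 15 mM, and c_J at that time is asked.

| setting | east | west | dusk | dawn | winter |
|---|---|---|---|---|---|
| L | 0.030 M | 0.15 M | 0.050 M | 0.10 M | 0.20 M |
| E | 15 mM (held) | 15 mM (held) | 15 mM (held) | 15 mM (held) | 15 mM (held) |
| remark | run made earlier | run made earlier |  |  |  |
| time |  |  | 30 d | 30 d | 30 d |

| run | time / d | J / % |
|---|---|---|
| east | 1.25 | 16.9 |
| east | 3.00 | 35.7 |
| east | 6.00 | 59.5 |
| east | 15.0 | 87.6 |
| west | 4.00 | 44.7 |
| west | 8.00 | 69.2 |
| west | 12.0 | 80.6 |
| west | 15.0 | 87.7 |

(readings scatter by 1 percentage point)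

- [J] at the end for dusk, dawn, winter, in this order
- the shape of the row from first to last (rises, then falls / falls, then rises / hardly changes / rises all the way / falls all the way)

- at the start none of E is in solution
- "hardly changes" means that all values lie within two and a half points (for a concentration: within two and a half percent of the largest)

East reads 35.7% J at 3.00 d. Taking J as the L consumed, that gives 4.71 d as the half-life of L, the time in which unreacted L halves at held E, a pseudo-first-order decay. West, with 5.00 times the charge, reads 4.68 d at 4.00 d.

The half-life need not be known closely. At 4.71 d, 30 d leaves 1.21% of the L. East's last reading gives a longer 4.98 d, which leaves 1.54%, a shift of 0.33 percentage points.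

The charge counts in full: at 15.0 d, east and west read 87.6% and 87.7%, so c_J is reckoned in proportion to the charge.

East's 87.6% stands 1.4 points below the decay, with a scatter of 1 point, and that gap may be a loss of J. If that loss grows in step with time, it reaches 2.8 points at 30 d, more than the shift from the half-life. This reckoning therefore commits to 96.0% of the charge: 0.0480 M, 0.0960 M and 0.192 M, rising all the way.

The forecast gives 0.0475 M, 0.095 M and 0.19 M, rises all the way, slightly lower, with the words “So J scales with L”. The flasks give 0.0451 M, 0.0904 M and 0.181 M, rises all the way.

    L + Q → J + G (k = 0.430 /M/h)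
    Q + J ⇌ Z + G (K = 14.0, k = 0.0110 /M/h)
    E ⇌ Q, rate k3*(csat - [Q]) (kL = 1.10 /h)

Carried to dawn, the half-life of 4.71 d leaves 1.21% of L at 30.0 d, and 1.0% of the charged L stands there unbound. In dusk, half of the turnover of L to J up to 30 d is done by 4.51 d, but half of the turnover of J to Z up to 30 d takes until 17.6 d, and at 3.28 d L uses Q 62 times as fast as the forward step from J does. At 30.0 d dusk holds 90.3% J and 8.73% Z of its charge.

(All runs stem from a simulated flask with constants of no real substance; the scatter is artificial.)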